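**Assumptions:** compound 1 is bought as the single (1S,2R) enantiomer (the toluene‑derived cis‑dihydrodiol, a commercial biocatalytic building block). (2E,6E)‑Farnesyl bromide is commercial. The minor Z‑isomer from the last step is removed by chromatography.

**Retrosynthetic overview**
1. Target 10 ⇐ late‑stage SeO2/TBHP allylic oxidation of the terminal isopropylidene of 9. An ene reaction is followed by a [2,3]‑sigmatropic shift that puts O on the E‑methyl.
2. 9 ⇐ acetylation of 8. The epoxide of 8 (ring formed last) ⇐ Darzens‑type 3‑exo closure of the C5 alkoxide onto the tertiary α‑bromoketone 7.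
3. 7 ⇐ α′‑bromination of 6 ⇐ α′‑farnesylation of enone 4 with (E,E)‑farnesyl bromide 5.
4. 4 ⇐ bis‑silylation, alkene‑selective reduction and allylic oxidation of cis‑diol 1. The cyclohexene ring already exists in 1, and 1 supplies the C4 and C5 stereocenters. C6 is set in steps 5–6.

---

**Step 1**
Reactants: 1, (1S,2R)-3-methylcyclohexa-3,5-diene-1,2-diol
Product: 2, (1S,2R)-1,2-bis(TBS-oxy)-3-methylcyclohexa-3,5-diene
Conditions: TBSOTf (2.5 equiv), 2,6-lutidine, CH2Cl2, −78 → 0 °C
Reagents that add atoms: TBSOTf, CC(C)(C)[Si](C)(C)OS(=O)(=O)C(F)(F)F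
Why: Buffered silylation protects the acid‑labile cis‑diol against aromatization and blocks the allylic oxygens, leaving both stereocenters untouched.

**Step 2**
Reactants: 2
Product: 3, (1S,2R)-1,2-bis(TBS-oxy)-3-methylcyclohex-3-ene
Conditions: NBSH (o-nitrobenzenesulfonylhydrazide, 4 equiv), Et3N, CH2Cl2, −20 → 0 °C
Reagents that add atoms: none
Why: Diimide reduction (syn H2 transfer) is selective for the less hindered disubstituted C5=C6 alkene over the trisubstituted methyl‑bearing alkene, and no stereocenter is affected.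

**Step 3**
Reactants: 3
Product: 4, (4R,5S)-4,5-bis(TBS-oxy)-3-methylcyclohex-2-en-1-one
Conditions: Mn(OAc)3·2H2O (0.2 equiv), TBHP (5 equiv), 3 Å MS, EtOAc, rt
Reagents that add atoms: tert-butyl hydroperoxide, CC(C)(C)OO
Why: Mn(III)/TBHP radical allylic oxidation converts the allylic CH2 on the CH= side of the alkene into the conjugated β‑methyl enone, while the OTBS‑bearing allylic CH cannot become a ketone.

**Step 4**
Reactants: 4; 5, (2E,6E)-farnesyl bromide
Product: 6, (4R,5S)-4,5-bis(TBS-oxy)-3-methyl-6-[(2E,6E)-3,7,11-trimethyldodeca-2,6,10-trien-1-yl]cyclohex-2-en-1-one (C6 epimeric mixture)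
Conditions: LDA (1.1 equiv), THF, −78 °C; then 5, HMPA, −78 → −40 °C
Reagents that add atoms: none (the alkylating agent is reactant 5)
Why: LDA deprotonates only the single enolizable α′‑CH2 (C6), and SN2 alkylation at the primary allylic bromide keeps the E,E‑geometry. The new C6 stereocenter is an epimeric mixture that is erased in step 5.

**Step 5**
Reactants: 6
Product: 7, (4R,5R,6S)-6-bromo-4,5-bis(TBS-oxy)-3-methyl-6-[(2E,6E)-3,7,11-trimethyldodeca-2,6,10-trien-1-yl]cyclohex-2-en-1-one
Conditions: LDA, TMSCl, THF, −78 °C; then NBS, −78 → −20 °C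
Reagents that add atoms: N-bromosuccinimide, O=C1CCC(=O)N1Br
Why: Electrophilic α‑bromination of the silyl dienol ether occurs on the face anti to the adjacent C5‑OTBS, which places the tertiary C–Br trans to O5 and sets the C6 configuration needed for the closure in step 6.

**Step 6**
Reactants: 7
Product: 8, (1R,5R,6R)-5-hydroxy-4-methyl-1-[(2E,6E)-3,7,11-trimethyldodeca-2,6,10-trien-1-yl]-7-oxabicyclo[4.1.0]hept-3-en-2-one
Conditions: TBAF (3 equiv), THF, −20 → 0 °C
Reagents that add atoms: none
Why: Fluoride unmasks both alkoxides. The C5 alkoxide displaces the trans‑diaxial tertiary α‑bromide (3‑exo‑tet, Darzens type) with inversion at C6, so the epoxide lies cis to the C4 oxygen and the farnesyl group ends up trans to it.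

**Step 7**
Reactants: 8
Product: 9, (1R,5R,6R)-5-acetoxy-4-methyl-1-[(2E,6E)-3,7,11-trimethyldodeca-2,6,10-trien-1-yl]-7-oxabicyclo[4.1.0]hept-3-en-2-one
Conditions: Ac2O, DMAP, pyridine, CH2Cl2, 0 °C
Reagents that add atoms: acetic anhydride, CC(=O)OC(C)=O
Why: Simple acylation of the secondary allylic alcohol, with no stereocenter affected.

**Step 8**
Reactants: 9
Product: 10, yanuthone L, (1R,5R,6R)-5-acetoxy-1-[(2E,6E,10E)-12-hydroxy-3,7,11-trimethyldodeca-2,6,10-trien-1-yl]-4-methyl-7-oxabicyclo[4.1.0]hept-3-en-2-one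
Conditions: SeO2 (0.1 equiv), TBHP (3 equiv, 5.5 M in decane), CH2Cl2, 0 °C → rt
Reagents that add atoms: tert-butyl hydroperoxide, CC(C)(C)OO
Why: Sharpless–Umbreit allylic oxidation on the most accessible terminal trisubstituted alkene proceeds by an ene reaction and then a [2,3]‑sigmatropic rearrangement of the allylseleninic acid, delivering OH to the E‑methyl.

---

**Compound list**
1 | (1S,2R)-3-methylcyclohexa-3,5-diene-1,2-diol | O[C@@H]1C(C)=CC=C[C@@H]1O | starting material
2 | (1S,2R)-1,2-bis(TBS-oxy)-3-methylcyclohexa-3,5-diene | CC(C)(C)[Si](C)(C)O[C@@H]1C(C)=CC=C[C@@H]1O[Si](C)(C)C(C)(C)C | intermediate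
3 | (1S,2R)-1,2-bis(TBS-oxy)-3-methylcyclohex-3-ene | CC(C)(C)[Si](C)(C)O[C@@H]1C(C)=CCC[C@@H]1O[Si](C)(C)C(C)(C)C | intermediate
4 | (4R,5S)-4,5-bis(TBS-oxy)-3-methylcyclohex-2-en-1-one | CC(C)(C)[Si](C)(C)O[C@@H]1C(C)=CC(=O)C[C@@H]1O[Si](C)(C)C(C)(C)C | intermediate
5 | (2E,6E)-farnesyl bromide | BrC/C=C(\C)CC/C=C(\C)CCC=C(C)C | starting material
6 | 6-farnesyl-4,5-bis(TBS-oxy)-3-methylcyclohex-2-en-1-one (C6 epimers) | CC(C)(C)[Si](C)(C)O[C@@H]1C(C)=CC(=O)C(C/C=C(\C)CC/C=C(\C)CCC=C(C)C)[C@@H]1O[Si](C)(C)C(C)(C)C | intermediate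
7 | 6-bromo-6-farnesyl-4,5-bis(TBS-oxy)-3-methylcyclohex-2-en-1-one | CC(C)(C)[Si](C)(C)O[C@@H]1C(C)=CC(=O)[C@](Br)(C/C=C(\C)CC/C=C(\C)CCC=C(C)C)[C@@H]1O[Si](C)(C)C(C)(C)C | intermediate
8 | 5-hydroxy epoxy-enone (12-methyl) | O[C@@H]1C(C)=CC(=O)[C@]2(C/C=C(\C)CC/C=C(\C)CCC=C(C)C)O[C@H]12 | intermediate
9 | 5-acetoxy epoxy-enone (12-methyl) | CC(=O)O[C@@H]1C(C)=CC(=O)[C@]2(C/C=C(\C)CC/C=C(\C)CCC=C(C)C)O[C@H]12 | intermediate
10 | yanuthone L | CC(=O)O[C@@H]1C(C)=CC(=O)[C@]2(C/C=C(\C)CC/C=C(\C)CC/C=C(\C)CO)O[C@H]12 | target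

**Total steps: 8. Longest linear sequence: 8.**

**Three steps most likely to fail**
1. **Step 8 (terminal SeO2 oxidation on a fully decorated substrate).** Competing oxidation of the internal alkenes or acid opening of the epoxide is possible. Fallback: oxidize farnesyl acetate with SeO2 first (well precedented), protect the new 12‑OH as its TIPS ether, convert to the bromide, and carry it through steps 4–7 as the alkylating agent, with final TIPS removal.
2. **Step 6 (Darzens‑type closure).** The diaxial geometry may not be reached, or E2 loss of HBr may give a dienone that aromatizes. Fallback: mask the C2=C3 enone as its β‑phenylselenide, form the C5=C6 enone from 6 by E1cB loss of the C5 silyloxide, epoxidize syn to the free C4–OH (H2O2/NaOH), acetylate, then restore the enone by selenoxide elimination. The C4 stereocenter from 1 then directs the epoxide.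
3. **Steps 4–5 (enolization of a β‑silyloxy ketone).** E1cB loss of the C5 silyloxide competes with alkylation and bromination. Fallback: convert 4 to its N,N‑dimethylhydrazone, alkylate the azaenolate with 5, and hydrolyze back to the ketone. This is a softer nucleophile that is less prone to β‑elimination.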